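**Retrosynthetic overview**
1. Platanetin is 3,5,7,8-tetrahydroxy-6-prenylflavone. The plan rests on ring A: the oxygens on C5 and C8 are para to each other and C6, ortho to the C5 oxygen, carries the prenyl group. This is the pattern of a 4-methoxyphenol made from a chromium methoxycarbene, a 1-alkyne and CO.
2. Key disconnection (C8–C7, C6–C5, C5–C4a): ring A of flavone 16 comes from the pentacarbonylchromium methoxy(pyranonyl)carbene 11, 5-methylhex-4-en-1-yne 14 and one carbonyl ligand; ring C supplies C4a and C8a.
3. Carbene 11 comes from acid chloride 7 by acylation of Na2Cr(CO)5 and O-methylation; 7 comes from kojic acid by C6 bromination, MOM protection, Suzuki phenylation and oxidation of the CH2OH group.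
4. The C7 hydroxyl is added after ring A: oxidation to the 5,8-quinone, epoxidation of C6=C7, base isomerisation to the 7-hydroxyquinone, reduction, MOM removal.
5. Ring order: ring C is bought as kojic acid, ring B is attached in step 3, ring A is closed last in step 8.

Key step: step 8

Remark: flavone numbering (O1, C2, C3, C4, C4a, C5–C8, C8a) is used for rings A and C; epoxide 18 is taken as the racemate, and the target has no stereocentre.

**Step 1**
Reactants: 1 kojic acid
Product: 2 2-bromo-3-hydroxy-6-(hydroxymethyl)-4H-pyran-4-one (6-bromokojic acid)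
Conditions: NBS, MeCN, 0 °C to rt
Reagents that add atoms: N-bromosuccinimide, O=C1CCC(=O)N1Br
Why: Electrophilic bromination of the enol should go to C6, the carbon next to the enolic hydroxyl, which is also where kojic acid takes Mannich and aldol electrophiles.

**Step 2**
Reactants: 2 2-bromo-3-hydroxy-6-(hydroxymethyl)-4H-pyran-4-one
Product: 3 2-bromo-6-(hydroxymethyl)-3-(methoxymethoxy)-4H-pyran-4-one
Conditions: MOMCl (1.1 equiv), K2CO3, acetone, 0 °C to rt
Reagents that add atoms: chloromethyl methyl ether, COCCl
Why: Williamson-type O-alkylation; carbonate deprotonates only the acidic enolic hydroxyl, so the primary alcohol should stay free.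

**Step 3**
Reactants: 3 2-bromo-6-(hydroxymethyl)-3-(methoxymethoxy)-4H-pyran-4-one; 4 phenylboronic acid
Product: 5 6-(hydroxymethyl)-3-(methoxymethoxy)-2-phenyl-4H-pyran-4-one
Conditions: Pd(PPh3)4 (5 mol %), K2CO3, dioxane/H2O, 85 °C
Reagents that add atoms: none
Why: Suzuki–Miyaura coupling; the C–Br bond at the beta position of the pyranone enone is activated for oxidative addition, and the free alcohol and MOM acetal tolerate aqueous carbonate.

**Step 4**
Reactants: 5 6-(hydroxymethyl)-3-(methoxymethoxy)-2-phenyl-4H-pyran-4-one
Product: 6 5-(methoxymethoxy)-4-oxo-6-phenyl-4H-pyran-2-carboxylic acid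
Conditions: TEMPO (0.2 equiv), PhI(OAc)2 (2.2 equiv), MeCN/H2O 1:1, rt
Reagents that add atoms: water, O
Why: Oxoammonium-mediated oxidation of the allylic-type primary alcohol to the aldehyde, whose hydrate is oxidised on to the acid; this avoids the strong mineral acid of a chromic acid oxidation, which would endanger the MOM ether.

**Step 5**
Reactants: 6 5-(methoxymethoxy)-4-oxo-6-phenyl-4H-pyran-2-carboxylic acid
Product: 7 5-(methoxymethoxy)-4-oxo-6-phenyl-4H-pyran-2-carbonyl chloride
Conditions: 1-chloro-N,N,2-trimethylprop-1-en-1-amine (1.2 equiv), CH2Cl2, 0 °C to rt; concentrate, use crude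
Reagents that add atoms: 1-chloro-N,N,2-trimethylprop-1-en-1-amine, CC(C)=C(Cl)N(C)C
Why: Acid chloride formation with an alpha-chloroenamine runs under neutral conditions and releases no HCl, so the MOM acetal should survive.

**Step 6**
Reactants: 7 5-(methoxymethoxy)-4-oxo-6-phenyl-4H-pyran-2-carbonyl chloride; 8 chromium hexacarbonyl
Product: 11 pentacarbonyl{methoxy[5-(methoxymethoxy)-4-oxo-6-phenyl-4H-pyran-2-yl]methylidene}chromium, via disodium pentacarbonylchromate 9 (not isolated), via sodium acylpentacarbonylchromate 10 (not isolated)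
Conditions: Cr(CO)6, NaC10H8 (sodium naphthalenide, 2 equiv), THF, −78 to 0 °C; then 7, THF, −78 °C; solvent exchange to CH2Cl2, Me3OBF4 (1.05 equiv), 0 °C
Reagents that add atoms: trimethyloxonium tetrafluoroborate, C[O+](C)C.F[B-](F)(F)F
Why: Acylation of the pentacarbonylchromate dianion by an acid chloride gives the same acylchromate that the Fischer carbene synthesis reaches from an organolithium, and O-methylation with one equivalent of oxonium salt should give the methoxycarbene; the anionic acylchromate oxygen is methylated far faster than the neutral pyranone carbonyl.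

**Step 7**
Reactants: 12 prenyl bromide; 13 ethynylmagnesium bromide
Product: 14 5-methylhex-4-en-1-yne
Conditions: HC≡CMgBr (1.5 equiv), CuCl (5 mol %), THF, 0 to 45 °C; distil
Reagents that add atoms: none
Why: Copper-catalysed SN2 coupling of an alkynyl Grignard reagent with a primary allylic bromide should give the skipped enyne by attack at the unhindered CH2 terminus, and distillation removes any lower-boiling branched isomer.

**Step 8**
Reactants: 11 pentacarbonyl{methoxy[5-(methoxymethoxy)-4-oxo-6-phenyl-4H-pyran-2-yl]methylidene}chromium; 14 5-methylhex-4-en-1-yne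
Product: 16 5-hydroxy-8-methoxy-3-(methoxymethoxy)-6-(3-methylbut-2-enyl)flavone, via chromium tricarbonyl arene complex 15 (not isolated)
Conditions: 14 (2 equiv), THF (0.05 M), 50 °C, Ar; then stir open to air, rt
Reagents that add atoms: none
Why: Thermal loss of one CO from 11 lets alkyne 14 coordinate and insert into the Cr=C bond with its unsubstituted terminus bonding to the carbene carbon (C8–C7); CO then inserts at the new carbene carbon to give a chromium-bound dienylketene (C6–C5), which closes onto pyranone C3 (C5–C4a) and tautomerises to the phenol, held first as the Cr(CO)3 complex 15 and released by air. The closest known reaction is the Dötz benzannulation of 2-furyl and 5,6-dihydro-4H-pyran-2-yl methoxycarbene chromium complexes with terminal alkynes, where an oxygen-bearing C=C of the carbene substituent plays the part taken here by the pyranone C2=C3 bond. Ring A closes by 6π electrocyclisation of the dienylketene, the carbonyl ligand becoming C5 and the pyranone supplying C4a and C8a. No stereocentre is formed. Insertion must be regioselective, and the size difference between H and the allylic CH2 group of the 1-alkyne should direct the substituted carbon toward the incoming CO, which puts the prenyl group on C6 beside the new C5 hydroxyl. Phenol formation must also win over furan or cyclobutenone formation, which the methoxy donor, THF at moderate temperature and the free hydrogen on pyranone C3 favour, while the skipped trisubstituted alkene of 14 is too close to the alkyne to be cyclopropanated.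

**Step 9**
Reactants: 16 5-hydroxy-8-methoxy-3-(methoxymethoxy)-6-(3-methylbut-2-enyl)flavone
Product: 17 3-(methoxymethoxy)-6-(3-methylbut-2-enyl)-2-phenyl-4H-chromene-4,5,8-trione
Conditions: (NH4)2Ce(NO3)6 (2.2 equiv), MeCN/H2O, 0 °C
Reagents that add atoms: water, O
Why: Oxidative demethylation of a 4-methoxyphenol to the para-quinone; the electron-rich ring A is oxidised well before the prenyl alkene, and the MOM acetal should survive brief exposure at 0 °C.

**Step 10**
Reactants: 17 3-(methoxymethoxy)-6-(3-methylbut-2-enyl)-2-phenyl-4H-chromene-4,5,8-trione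
Product: 18 racemic 6,7-epoxy-6,7-dihydro-3-(methoxymethoxy)-6-(3-methylbut-2-enyl)-2-phenyl-4H-chromene-4,5,8-trione
Conditions: H2O2 (30 % aq.), Na2CO3, THF/H2O, 0 °C
Reagents that add atoms: hydrogen peroxide, OO
Why: Weitz–Scheffer nucleophilic epoxidation; hydroperoxide adds to the unhindered C7 of the enedione and the enolate closes the oxirane, leaving the prenyl alkene and the oxygen-substituted C4a=C8a bond alone, and the two new stereocentres (C6, C7) form as a racemate with the oxirane necessarily cis-fused before both are erased in step 11.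

**Step 11**
Reactants: 18 racemic 6,7-epoxy-6,7-dihydro-3-(methoxymethoxy)-6-(3-methylbut-2-enyl)-2-phenyl-4H-chromene-4,5,8-trione
Product: 19 7-hydroxy-3-(methoxymethoxy)-6-(3-methylbut-2-enyl)-2-phenyl-4H-chromene-4,5,8-trione
Conditions: DBU (1.1 equiv), CH2Cl2, 0 °C; then aq. citric acid
Reagents that add atoms: none
Why: Base-induced isomerisation of an epoxyquinone that bears an oxirane hydrogen (E1cB-type: removal of the C7–H alpha to the C8 carbonyl with opening of the C6–O bond), driven by formation of the acidic 2-hydroxyquinone, should place the hydroxyl on C7 and remove both stereocentres.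

**Step 12**
Reactants: 19 7-hydroxy-3-(methoxymethoxy)-6-(3-methylbut-2-enyl)-2-phenyl-4H-chromene-4,5,8-trione
Product: 20 5,7,8-trihydroxy-3-(methoxymethoxy)-6-(3-methylbut-2-enyl)flavone
Conditions: Na2S2O4, EtOAc/H2O, rt, Ar
Reagents that add atoms: none
Why: Two-phase dithionite reduction of a quinone to the hydroquinone is fast and should leave the alkene, the MOM acetal and the pyranone untouched.

**Step 13**
Reactants: 20 5,7,8-trihydroxy-3-(methoxymethoxy)-6-(3-methylbut-2-enyl)flavone
Product: 21 platanetin (3,5,7,8-tetrahydroxy-6-(3-methylbut-2-enyl)flavone)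
Conditions: HCl (3 M aq.), MeOH, 45 °C, Ar
Reagents that add atoms: none
Why: Acid-catalysed acetal exchange removes the MOM group; dilute acid, moderate temperature and argon should keep the prenyl group from cyclising onto the flanking hydroxyls and the hydroquinone from reoxidising.

**Compound list**
1 | kojic acid | OCc1cc(=O)c(O)co1 | starting material
2 | 2-bromo-3-hydroxy-6-(hydroxymethyl)-4H-pyran-4-one | OCc1cc(=O)c(O)c(Br)o1 | intermediate
3 | 2-bromo-6-(hydroxymethyl)-3-(methoxymethoxy)-4H-pyran-4-one | OCc1cc(=O)c(OCOC)c(Br)o1 | intermediate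
4 | phenylboronic acid | OB(O)c1ccccc1 | starting material
5 | 6-(hydroxymethyl)-3-(methoxymethoxy)-2-phenyl-4H-pyran-4-one | OCc1cc(=O)c(OCOC)c(-c2ccccc2)o1 | intermediate
6 | 5-(methoxymethoxy)-4-oxo-6-phenyl-4H-pyran-2-carboxylic acid | OC(=O)c1cc(=O)c(OCOC)c(-c2ccccc2)o1 | intermediate
7 | 5-(methoxymethoxy)-4-oxo-6-phenyl-4H-pyran-2-carbonyl chloride | ClC(=O)c1cc(=O)c(OCOC)c(-c2ccccc2)o1 | intermediate
8 | chromium hexacarbonyl | O=C=[Cr](=C=O)(=C=O)(=C=O)(=C=O)=C=O | starting material
9 | disodium pentacarbonylchromate | [Na+].[Na+].O=C=[Cr-2](=C=O)(=C=O)(=C=O)=C=O | intermediate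
10 | sodium pentacarbonyl[5-(methoxymethoxy)-4-oxo-6-phenyl-4H-pyran-2-carbonyl]chromate | [Na+].O=C(c1cc(=O)c(OCOC)c(-c2ccccc2)o1)[Cr-](=C=O)(=C=O)(=C=O)(=C=O)=C=O | intermediate
11 | pentacarbonyl{methoxy[5-(methoxymethoxy)-4-oxo-6-phenyl-4H-pyran-2-yl]methylidene}chromium | COC(=[Cr](=C=O)(=C=O)(=C=O)(=C=O)=C=O)c1cc(=O)c(OCOC)c(-c2ccccc2)o1 | intermediate
12 | prenyl bromide (1-bromo-3-methylbut-2-ene) | CC(C)=CCBr | starting material
13 | ethynylmagnesium bromide | C#C[Mg]Br | starting material
14 | 5-methylhex-4-en-1-yne | C#CCC=C(C)C | intermediate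
15 | tricarbonylchromium complex of 16, η6-bound to ring A (the η6 bond is written as a dot) | CC(C)=CCc1cc(OC)c2oc(-c3ccccc3)c(OCOC)c(=O)c2c1O.O=C=[Cr](=C=O)=C=O | intermediate
16 | 5-hydroxy-8-methoxy-3-(methoxymethoxy)-6-(3-methylbut-2-enyl)flavone | CC(C)=CCc1cc(OC)c2oc(-c3ccccc3)c(OCOC)c(=O)c2c1O | intermediate
17 | 3-(methoxymethoxy)-6-(3-methylbut-2-enyl)-2-phenyl-4H-chromene-4,5,8-trione | CC(C)=CCC1=CC(=O)c2oc(-c3ccccc3)c(OCOC)c(=O)c2C1=O | intermediate
18 | racemic 6,7-epoxy-6,7-dihydro derivative of 17, oxirane cis-fused (one enantiomer drawn) | CC(C)=CC[C@@]12O[C@@H]1C(=O)c1oc(-c3ccccc3)c(OCOC)c(=O)c1C2=O | intermediate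
19 | 7-hydroxy-3-(methoxymethoxy)-6-(3-methylbut-2-enyl)-2-phenyl-4H-chromene-4,5,8-trione | CC(C)=CCC1=C(O)C(=O)c2oc(-c3ccccc3)c(OCOC)c(=O)c2C1=O | intermediate
20 | 5,7,8-trihydroxy-3-(methoxymethoxy)-6-(3-methylbut-2-enyl)flavone | CC(C)=CCc1c(O)c(O)c2oc(-c3ccccc3)c(OCOC)c(=O)c2c1O | intermediate
21 | platanetin | CC(C)=CCc1c(O)c(O)c2oc(-c3ccccc3)c(O)c(=O)c2c1O | target

**Step count**
Total: 13 steps. Longest linear sequence: 12 steps (steps 1–6 and 8–13, from kojic acid); step 7 is a one-step side branch.

**Steps most likely to fail**

Step 8. After alkyne insertion, the vinylcarbene carrying the electron-poor pyranonyl group may not insert CO or may not electrocyclise onto the pyranone C2=C3 bond. The reaction would then divert to furan or cyclobutenone formation, or the carbene would decompose before insertion. The fallback gives up the ring A construction; it sets out from prenyl bromide 12 and comes back at the target 21. Direct nuclear C-prenylation of commercial galangin F1 with 12 (NaOMe, MeOH, rt) should give 6-prenylgalangin F2 after separation from the 8-isomer and the O-prenyl ethers. Elbs persulfate oxidation (K2S2O8, aq. KOH/pyridine, 0 °C to rt) then oxidises the only free ring A position, C8, para to the 5-hydroxyl, giving the potassium 8-O-sulfate F3. Brief warming of F3 with dilute HCl in the presence of Na2SO3 should hydrolyse it to 21.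

Step 6. The strongly reducing pentacarbonylchromate dianion may transfer an electron to the pyranone or add in conjugate fashion instead of being acylated cleanly, or methylation may occur at the pyranone carbonyl. The fallback uses the organolithium route of the Fischer carbene synthesis; it sets out from acid 6 and comes back at carbene 11. Protodecarboxylation (Ag2CO3 cat., AcOH, DMSO, 120 °C) should give 3-(methoxymethoxy)-2-phenyl-4H-pyran-4-one F4. Deprotonation next to the ring oxygen with lithium 2,2,6,6-tetramethylpiperidide (THF, −78 °C) gives the 6-lithio pyranone F5, which adds to Cr(CO)6 8 to give the lithium acylchromate F6. O-Methylation of F6 with Me3OBF4 gives 11.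

Step 11. The base may attack C8a, the vinylogous ester carbon of the epoxydione, and open the pyranone ring, or deprotonation at the oxirane carbon may be too slow and the epoxide may decompose. The fallback avoids the epoxide altogether (so it also bypasses step 10); it sets out from quinone 17 and comes back at the target 21. Thiele–Winter acetoxylation (Ac2O, cat. BF3·OEt2, 0 °C) adds acetate at C7, the only free quinone position, and acetylates the resulting hydroquinone. The MOM ether is expected to be exchanged for acetate under these conditions, giving 3,5,7,8-tetraacetoxy-6-(3-methylbut-2-enyl)flavone F7; the mild Lewis acid and low temperature are chosen to spare the prenyl alkene. Deacetylation of F7 (K2CO3, degassed MeOH, Ar, 0 °C; then dilute acid) should give 21.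

**Further compounds**
F1 | step 8 | galangin (3,5,7-trihydroxyflavone) | O=c1c(O)c(-c2ccccc2)oc2cc(O)cc(O)c12
F2 | step 8 | 6-prenylgalangin (3,5,7-trihydroxy-6-(3-methylbut-2-enyl)flavone) | CC(C)=CCc1c(O)cc2oc(-c3ccccc3)c(O)c(=O)c2c1O
F3 | step 8 | potassium salt of platanetin 8-O-sulfate | CC(C)=CCc1c(O)c(OS(=O)(=O)[O-])c2oc(-c3ccccc3)c(O)c(=O)c2c1O.[K+]
F4 | step 6 | 3-(methoxymethoxy)-2-phenyl-4H-pyran-4-one | COCOc1c(-c2ccccc2)occc1=O
F5 | step 6 | 6-lithio-3-(methoxymethoxy)-2-phenyl-4H-pyran-4-one | [Li]c1cc(=O)c(OCOC)c(-c2ccccc2)o1
F6 | step 6 | lithium pentacarbonyl[5-(methoxymethoxy)-4-oxo-6-phenyl-4H-pyran-2-carbonyl]chromate | [Li+].O=C(c1cc(=O)c(OCOC)c(-c2ccccc2)o1)[Cr-](=C=O)(=C=O)(=C=O)(=C=O)=C=O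
F7 | step 11 | 3,5,7,8-tetraacetoxy-6-(3-methylbut-2-enyl)flavone | CC(C)=CCc1c(OC(C)=O)c(OC(C)=O)c2oc(-c3ccccc3)c(OC(C)=O)c(=O)c2c1OC(C)=O
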